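## Analysis of the target

Compound 21 is an acyclic 8-O-4′ neolignan. Its C7–C8–C9 chain has a benzylic C7 carrying ring A (3-methoxy-4-(1,3-dihydroxypropan-2-yloxy)phenyl) and a secondary hydroxyl, a C8 carrying the ether oxygen to ring B (2,6-dimethoxy-4-(3-hydroxypropyl)phenyl), and a primary CH2OH at C9. The only stereocenters are C7 and C8, both R, which is the threo relationship; the glyceryl carbon on ring A has two identical CH2OH arms and is not stereogenic. Because the array is acyclic, no ring can relay stereochemistry, so relative and absolute configuration at two adjacent carbons must come from the bond-forming events themselves. The sensitive groups are the benzylic C7–OH para to an alkoxy group (ionisation under acid, hydrogenolysis), the C8 aryloxy group (a good leaving group β to any carbanion, enolate or borate at C7), and four primary hydroxyls that need masking. The C8–O bond joins a secondary carbon to a phenol with two ortho methoxy groups, a poor case for Mitsunobu or SN2 etherification. The strategy rests on C7: it bears ring A, a hydroxyl, a hydrogen and C8, so the hydroxyl can be carried as a C7–B bond and the C1–C7 bond can be made by shifting the ring A aryl group from boron to C7. The C8 aryloxy group can be delivered the same way, from boron to an α-chloro carbon.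

## Retrosynthetic reasoning

**21 ⇒ 20.** The last disconnection removes three benzyl groups, from O9 and from the two glyceryl oxygens on ring A. Benzyl ethers survive the organolithium, Grignard, borane and peroxide steps that precede and leave together by hydrogenolysis without touching C7 or C8. The forward step has to cleave three primary alkyl benzyl ethers while keeping the benzylic C7–O bond.

**20 ⇒ 18.** Two C–O bonds are traced back to C–B bonds: the C7 hydroxyl to the C7 boronic ester of 18, and the terminal hydroxyl of the ring B side chain to the anti-Markovnikov hydroboration adduct 19 of an allyl group. This lets ring B enter as the unprotected allyl phenol 7, and one oxidation serves both boron atoms. The forward reaction must oxidise with retention at C7 and without β-elimination of boron and the C8 aryloxide.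

**18 ⇒ 12 + 16 (key disconnection).** The C1–C7 bond is cut. C7 is the one carbon where a C–C bond joins the two halves and where bond formation and stereocenter formation can be the same event. A cut at C7–C8 would instead need a C8 nucleophile flanked by leaving groups, or aldol-type chemistry with only kinetic diastereocontrol. The gain is convergence: ring A with its protected glyceryl ether arrives as Grignard reagent 16, and the three-carbon chain with ring B arrives as α-chloro boronate 12. The forward reaction has to move the aryl group from boron to C7 with inversion, displacing chloride, faster than the borate 17 can fragment.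

**16 ⇒ 15 ⇒ 13 + 14.** The carbon–metal bond of 16 comes from the C–Br bond of 15 by direct metal insertion. The aryl–O–CH bond of 15 is cut to phenol 13 and alcohol 14 (Mitsunobu etherification). Ring A has only one ortho substituent and the carbinol carbon of 14 is achiral, so this ether is unproblematic.

**12 ⇒ 10.** C7 is removed as a chloromethylene unit inserted into the B–C8 bond of 10. The forward insertion must move C8 from boron to the new carbon with retention and set the C7–Cl configuration under the control of the diol on boron.

**10 ⇒ 6 + 7.** The C8–O bond is cut: phenoxide 8, made from 7, replaces the chloride of 6 with inversion. The hindered phenoxide is first bound to boron (borate 9) and then delivered to the adjacent carbon, which sidesteps a direct SN2 attack at a secondary centre.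

**6 ⇒ 4.** C8 is removed by the same chloromethylene insertion. Working back from 21, both chlorides (C8 in 6, C7 in 12) must be R; one director therefore serves both insertions, and it must be the (S,S)-diol 2. The mirror-image director would carry the same sequence to the enantiomer of 21.

**4 ⇒ 1 + 2.** Ligand exchange at boron: the fluorides of 1 are exchanged for diol 2 by way of boronic acid 3.

## Alternatives that were turned down

**Alternative 1:** The disconnection runs across C7–C8 of the ethyl (Z)-2-aryloxy-3-arylacrylate A1, which already holds both rings; the C7–O bond is traced to a C7–B bond and C8 receives a hydrogen. In the forward sense a copper boryl species (CuCl, NaOtBu, chiral bisphosphine, B2pin2) adds to C7 of A1 and methanol protonates the enolate at C8 to give the syn boryl ester A2. Oxidation of boron, ester reduction and removal of the acetonide and silyl groups would finish.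
- For: A1 is assembled by O-alkylation and a condensation from simple ring A and ring B building blocks. The chirality source is catalytic. The acid- and fluoride-labile protecting groups avoid a hydrogenolysis next to the benzylic alcohol. On step count and on that last point it is stronger than the chosen route.
- Against: C8 is created by protonation of an acyclic enolate, an event with no built-in stereochemical course, so threo versus erythro depends on the catalyst and on the alkene geometry of A1. The C8–H of A2 stays epimerisable next to the ester in an alkoxide medium. The aryloxy group makes A1 an electron-rich, trisubstituted enol-ether-type acceptor, which slows borylcupration. A2 carries boron β to the aryloxide just as 18 does, and has an acidic α-hydrogen in addition.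
- Comparison: the chosen strategy gives up catalytic economy and accepts cryogenic stoichiometric steps. In exchange, each centre arises from a displacement at carbon whose stereochemical course is fixed by mechanism.

**Alternative 2:** The bond cut is C7–H of the racemic keto ester A3. RuCl(p-cymene)(TsDPEN) with HCO2H/NEt3 would reduce the ketone while C8 epimerises through the enol, so that one enantiomer is drained to the syn hydroxy ester A4 with C7 and C8 as in 21. Hydride reduction of the two ester groups and acetonide hydrolysis would complete the synthesis.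
- For: it is the shortest route, forms the C7–OH directly without boron, is catalytic, and sets both centres in one step from a racemate. Transfer hydrogenation with dynamic kinetic resolution is well established for β-keto esters with an α-heteroatom. On step economy and scalability it is stronger than the chosen strategy.
- Against: the syn or anti sense of the dynamic resolution depends on the α-substituent, and for an aryloxy group with two ortho methoxy groups neither sense nor level is secured by structure. The ketone of A3 is deactivated by the para-alkoxy ring A. A4 is a β-hydroxy ester that can undergo retro-aldol cleavage or C8 epimerisation during the basic hydride reduction that must follow.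
- Comparison: the chosen strategy replaces a selectivity that depends on relative rates of epimerisation and reduction with two stereospecific inversions under one director, so threo follows from mechanism. The price is more steps and stoichiometric organometallic reagents.

**Alternative 3:** The bond cut is O–C4′ of the aryl ether, and ring B is grown from a cyclohexane-1,3-dione instead of being brought in as an arene. The 7,9-O-silylene (7R,8R)-triol A5, with its free C8 hydroxyl, would react with the diazo dione A6 under Rh2(OAc)4; the rhodium carbenoid inserts into the O–H bond to give the 2-alkoxy-3-hydroxycyclohexenone A7. A7 must then be dehydrogenated to the resorcinol level and O-methylated twice.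
- For: both stereocenters of A5 would come from an asymmetric dihydroxylation, a very dependable source, and the key step does not touch them because the C8–O bond is never broken. It avoids using a di-ortho-substituted phenoxide as a nucleophile at a secondary carbon, which is the weakest preparative point of the chosen route (step 3); on that point it is stronger.
- Against: O–H insertion into a hindered secondary alcohol flanked by a silylene ring competes with Wolff rearrangement and with ylide formation at the neighbouring oxygens. Aromatisation of A7 needs an oxidant in the presence of the electron-rich ring A and its benzylic silyl ether, then a double methylation, so several steps of uncertain chemoselectivity follow the key step. It is the longest of the routes.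
- Comparison: the chosen strategy introduces ring B intact in one step and finishes two steps after its key step.

Key step: step 7

Assumption: chloromethylene insertion into boronic esters of C2-symmetric 1,2-diols follows the established sense in which an (R,R)-diol gives the (αS)-chloride and an (S,S)-diol the (αR)-chloride (priorities Cl > C > B > H); both chlorides of this route must be (αR), so the director is the (S,S)-diol 2, whereas the (R,R)-diol would carry the same sequence to the (7S,8S) enantiomer of 21.

## Route

Step 1
Reactants: 1 potassium (benzyloxymethyl)trifluoroborate; 2 (1S,2S)-1,2-dicyclohexylethane-1,2-diol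
Product: 4 (4S,5S)-2-(benzyloxymethyl)-4,5-dicyclohexyl-1,3,2-dioxaborolane, via (benzyloxymethyl)boronic acid 3 (not isolated)
Conditions: TMSCl, H2O, MeCN, rt; then 2, MgSO4, Et2O, rt
Reagents that add atoms: none
Why: Fluoride abstraction by the chlorosilane in wet acetonitrile hydrolyses the trifluoroborate to boronic acid 3, which condenses with diol 2 under dehydration (boronic ester formation). No stereocenter is formed; the C2-symmetric director is installed unchanged.

Step 2
Reactants: 4 (4S,5S)-2-(benzyloxymethyl)-4,5-dicyclohexyl-1,3,2-dioxaborolane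
Product: 6 (4S,5S)-2-[(1R)-2-(benzyloxy)-1-chloroethyl]-4,5-dicyclohexyl-1,3,2-dioxaborolane, via lithium dichloromethyl borate 5 (not isolated)
Conditions: CH2Cl2, n-BuLi, THF, −100 °C; 4; ZnCl2, −100 °C → rt
Reagents that add atoms: dichloromethane, ClCCl
Why: Matteson homologation: LiCHCl2 adds to boron to give borate 5, and with ZnCl2 bridging a ring oxygen and the departing chloride the CH2OBn group migrates to carbon with loss of one chloride. The (S,S)-diol makes the two chlorides diastereotopic and selects the one whose loss gives the (R)-chloride at C8. ZnCl2 also binds free chloride, which would otherwise epimerise the product.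

Step 3
Reactants: 6 (4S,5S)-2-[(1R)-2-(benzyloxy)-1-chloroethyl]-4,5-dicyclohexyl-1,3,2-dioxaborolane; 7 4-allyl-2,6-dimethoxyphenol
Product: 10 (4S,5S)-2-[(1S)-1-(4-allyl-2,6-dimethoxyphenoxy)-2-(benzyloxy)ethyl]-4,5-dicyclohexyl-1,3,2-dioxaborolane, via sodium 4-allyl-2,6-dimethoxyphenoxide 8 (not isolated), via sodium aryloxy borate 9 (not isolated)
Conditions: 7, NaH, THF, 0 °C; then 6, THF–DMSO, rt → 50 °C
Reagents that add atoms: none
Why: Substitution of an α-chloro boronic ester through a borate: phenoxide 8 adds to boron (9) and the aryloxy group shifts to C8 anti to chloride, so the C8–O bond forms with inversion, (R)-chloride to (S)-ether. The known counterpart is the alkoxide displacement of Matteson chloro boronates; DMSO raises the reactivity of the hindered phenoxide.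

Step 4
Reactants: 10 (4S,5S)-2-[(1S)-1-(4-allyl-2,6-dimethoxyphenoxy)-2-(benzyloxy)ethyl]-4,5-dicyclohexyl-1,3,2-dioxaborolane
Product: 12 (4S,5S)-2-[(1R,2R)-2-(4-allyl-2,6-dimethoxyphenoxy)-3-(benzyloxy)-1-chloropropyl]-4,5-dicyclohexyl-1,3,2-dioxaborolane, via lithium dichloromethyl borate 11 (not isolated)
Conditions: CH2Cl2, n-BuLi, THF, −100 °C; 10; ZnCl2, −100 °C → rt
Reagents that add atoms: dichloromethane, ClCCl
Why: Second Matteson homologation under the same director: the α-aryloxyalkyl group migrates from boron with retention at C8 (its descriptor changes from S to R only because C7 replaces boron), and the (S,S)-diol again delivers the (R)-chloride, now at C7. The allyl group is inert to the carbenoid at −100 °C; the mixture is not heated because 11 and 12 carry an aryloxy group β to boron.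

Step 5
Reactants: 13 4-bromo-2-methoxyphenol; 14 1,3-bis(benzyloxy)propan-2-ol
Product: 15 1-{[1,3-bis(benzyloxy)propan-2-yl]oxy}-4-bromo-2-methoxybenzene
Conditions: PPh3, DIAD, THF, 0 °C → 40 °C
Reagents that add atoms: none
Why: Mitsunobu etherification of phenol 13 with secondary alcohol 14. The carbinol carbon bears two identical arms, so the inversion has no stereochemical consequence, and the aryl bromide is untouched.

Step 6
Reactants: 15 1-{[1,3-bis(benzyloxy)propan-2-yl]oxy}-4-bromo-2-methoxybenzene
Product: 16 {4-[1,3-bis(benzyloxy)propan-2-yloxy]-3-methoxyphenyl}magnesium bromide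
Conditions: Mg turnings, I2 (cat.), THF, 45 °C
Reagents that add atoms: magnesium, [Mg]
Why: Oxidative insertion of magnesium into the aryl C–Br bond (Grignard formation). The ether groups are inert; the solution is titrated and used directly.

Step 7
Reactants: 12 (4S,5S)-2-[(1R,2R)-2-(4-allyl-2,6-dimethoxyphenoxy)-3-(benzyloxy)-1-chloropropyl]-4,5-dicyclohexyl-1,3,2-dioxaborolane; 16 {4-[1,3-bis(benzyloxy)propan-2-yloxy]-3-methoxyphenyl}magnesium bromide
Product: 18 (4S,5S)-2-[(1R,2S)-2-(4-allyl-2,6-dimethoxyphenoxy)-3-(benzyloxy)-1-{4-[1,3-bis(benzyloxy)propan-2-yloxy]-3-methoxyphenyl}propyl]-4,5-dicyclohexyl-1,3,2-dioxaborolane, via bromomagnesium aryl borate 17 (not isolated)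
Conditions: 16 (1.05 equiv) added to 12, THF, −78 °C; −78 °C → 0 °C; aq NH4Cl, 0 °C
Reagents that add atoms: none
Why: Grignard reagent 16 adds to the trigonal boron of 12 at −78 °C to give the tetracoordinate borate 17; on warming, the ring A aryl group shifts from boron to C7 anti-periplanar to the C–Cl bond, chloride leaves as MgBrCl and the C1–C7 bond forms (1,2-metallate rearrangement). The closest known reaction is the displacement of the chloride of Matteson α-chloro boronic esters by aryl and alkyl Grignard reagents. No ring is closed. The only new stereocenter is C7: the shift is stereospecific with inversion, so its configuration is controlled by the C–Cl configuration that diol 2 set in step 4, and the aryl group ends on the face opposite to where chlorine was (the descriptor stays R because the priorities change). C8 is not involved; its descriptor changes from R to S only because C7 now carries carbon and boron instead of chlorine. The selectivity needed is chemoselectivity within 17: aryl migration must beat ring-oxygen migration and anti-elimination of boron with the C8 aryloxide. Aryl is a good migrating group and the α-chloride is a better nucleofuge in the 1,2-shift than aryloxide is in elimination, while the bulky dicyclohexyl dioxaborolane shields 18 from a second addition. One equivalent of titrated 16, low temperature and a mildly acidic quench keep the β-aryloxy boronate 18 from eliminating.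

Step 8
Reactants: 18 (4S,5S)-2-[(1R,2S)-2-(4-allyl-2,6-dimethoxyphenoxy)-3-(benzyloxy)-1-{4-[1,3-bis(benzyloxy)propan-2-yloxy]-3-methoxyphenyl}propyl]-4,5-dicyclohexyl-1,3,2-dioxaborolane
Product: 20 (1R,2R)-3-(benzyloxy)-1-{4-[1,3-bis(benzyloxy)propan-2-yloxy]-3-methoxyphenyl}-2-[4-(3-hydroxypropyl)-2,6-dimethoxyphenoxy]propan-1-ol, via B-alkyl-9-borabicyclo[3.3.1]nonane adduct 19 (not isolated)
Conditions: 9-BBN, THF, 0 °C → rt; then aq NaHCO3, 30% H2O2, 0 °C → rt
Reagents that add atoms: hydrogen peroxide, OO
Why: 9-BBN hydroborates the terminal alkene anti-Markovnikov (19) without touching the boronic ester, and buffered peroxide then oxidises both C–B bonds by 1,2-shift from boron to oxygen with retention, giving (R)-C7–OH and the primary alcohol in one operation. Mild base and low temperature disfavour β-elimination of boron and aryloxide; diol 2 is released and can be recovered. With oxygen on C7 the C8 descriptor returns to R without any change at that carbon.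

Step 9
Reactants: 20 (1R,2R)-3-(benzyloxy)-1-{4-[1,3-bis(benzyloxy)propan-2-yloxy]-3-methoxyphenyl}-2-[4-(3-hydroxypropyl)-2,6-dimethoxyphenoxy]propan-1-ol
Product: 21 (1R,2R)-1-[4-(1,3-dihydroxypropan-2-yloxy)-3-methoxyphenyl]-2-[4-(3-hydroxypropyl)-2,6-dimethoxyphenoxy]propane-1,3-diol
Conditions: H2 (1 atm), Pd/C, EtOAc–EtOH, rt
Reagents that add atoms: none
Why: Catalytic hydrogenolysis of the three primary alkyl benzyl ethers. Under neutral conditions the benzylic C7–OH and the aryl ethers should be retained, and neither stereocenter is involved.

## Compound list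

1 | potassium (benzyloxymethyl)trifluoroborate | [K+].F[B-](F)(F)COCc1ccccc1 | starting material
2 | (1S,2S)-1,2-dicyclohexylethane-1,2-diol | O[C@@H](C1CCCCC1)[C@@H](O)C1CCCCC1 | starting material
3 | (benzyloxymethyl)boronic acid (not isolated) | OB(O)COCc1ccccc1 | intermediate
4 | (4S,5S)-2-(benzyloxymethyl)-4,5-dicyclohexyl-1,3,2-dioxaborolane | C(OCc1ccccc1)B1O[C@@H](C2CCCCC2)[C@H](C2CCCCC2)O1 | intermediate
5 | lithium dichloromethyl borate of 4 (not isolated) | [Li+].ClC(Cl)[B-]1(COCc2ccccc2)O[C@@H](C2CCCCC2)[C@H](C2CCCCC2)O1 | intermediate
6 | (4S,5S)-2-[(1R)-2-(benzyloxy)-1-chloroethyl]-4,5-dicyclohexyl-1,3,2-dioxaborolane | Cl[C@@H](COCc1ccccc1)B1O[C@@H](C2CCCCC2)[C@H](C2CCCCC2)O1 | intermediate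
7 | 4-allyl-2,6-dimethoxyphenol | C=CCc1cc(OC)c(O)c(OC)c1 | starting material
8 | sodium 4-allyl-2,6-dimethoxyphenoxide (not isolated) | [Na+].[O-]c1c(OC)cc(CC=C)cc1OC | intermediate
9 | sodium aryloxy borate from 6 and 8 (not isolated) | [Na+].Cl[C@@H](COCc1ccccc1)[B-]1(Oc2c(OC)cc(CC=C)cc2OC)O[C@@H](C2CCCCC2)[C@H](C2CCCCC2)O1 | intermediate
10 | (4S,5S)-2-[(1S)-1-(4-allyl-2,6-dimethoxyphenoxy)-2-(benzyloxy)ethyl]-4,5-dicyclohexyl-1,3,2-dioxaborolane | C=CCc1cc(OC)c(O[C@H](COCc2ccccc2)B2O[C@@H](C3CCCCC3)[C@H](C3CCCCC3)O2)c(OC)c1 | intermediate
11 | lithium dichloromethyl borate of 10 (not isolated) | [Li+].ClC(Cl)[B-]1([C@@H](COCc2ccccc2)Oc2c(OC)cc(CC=C)cc2OC)O[C@@H](C2CCCCC2)[C@H](C2CCCCC2)O1 | intermediate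
12 | (4S,5S)-2-[(1R,2R)-2-(4-allyl-2,6-dimethoxyphenoxy)-3-(benzyloxy)-1-chloropropyl]-4,5-dicyclohexyl-1,3,2-dioxaborolane | Cl[C@H](B1O[C@@H](C2CCCCC2)[C@H](C2CCCCC2)O1)[C@@H](COCc1ccccc1)Oc1c(OC)cc(CC=C)cc1OC | intermediate
13 | 4-bromo-2-methoxyphenol | COc1cc(Br)ccc1O | starting material
14 | 1,3-bis(benzyloxy)propan-2-ol | OC(COCc1ccccc1)COCc1ccccc1 | starting material
15 | 1-{[1,3-bis(benzyloxy)propan-2-yl]oxy}-4-bromo-2-methoxybenzene | COc1cc(Br)ccc1OC(COCc1ccccc1)COCc1ccccc1 | intermediate
16 | {4-[1,3-bis(benzyloxy)propan-2-yloxy]-3-methoxyphenyl}magnesium bromide (THF solution) | COc1cc([Mg]Br)ccc1OC(COCc1ccccc1)COCc1ccccc1 | intermediate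
17 | bromomagnesium aryl borate from 12 and 16 (not isolated) | Br[Mg+].Cl[C@H]([B-]1(c2ccc(OC(COCc3ccccc3)COCc3ccccc3)c(OC)c2)O[C@@H](C2CCCCC2)[C@H](C2CCCCC2)O1)[C@@H](COCc1ccccc1)Oc1c(OC)cc(CC=C)cc1OC | intermediate
18 | (4S,5S)-2-[(1R,2S)-2-(4-allyl-2,6-dimethoxyphenoxy)-3-(benzyloxy)-1-{4-[1,3-bis(benzyloxy)propan-2-yloxy]-3-methoxyphenyl}propyl]-4,5-dicyclohexyl-1,3,2-dioxaborolane | COc1cc([C@@H](B2O[C@@H](C3CCCCC3)[C@H](C3CCCCC3)O2)[C@@H](COCc2ccccc2)Oc2c(OC)cc(CC=C)cc2OC)ccc1OC(COCc1ccccc1)COCc1ccccc1 | intermediate
19 | B-alkyl-9-borabicyclo[3.3.1]nonane adduct of 18 at the terminal carbon of the former allyl group (not isolated) | COc1cc([C@@H](B2O[C@@H](C3CCCCC3)[C@H](C3CCCCC3)O2)[C@@H](COCc2ccccc2)Oc2c(OC)cc(CCCB3C4CCCC3CCC4)cc2OC)ccc1OC(COCc1ccccc1)COCc1ccccc1 | intermediate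
20 | (1R,2R)-3-(benzyloxy)-1-{4-[1,3-bis(benzyloxy)propan-2-yloxy]-3-methoxyphenyl}-2-[4-(3-hydroxypropyl)-2,6-dimethoxyphenoxy]propan-1-ol | COc1cc([C@@H](O)[C@@H](COCc2ccccc2)Oc2c(OC)cc(CCCO)cc2OC)ccc1OC(COCc1ccccc1)COCc1ccccc1 | intermediate
21 | (1R,2R)-1-[4-(1,3-dihydroxypropan-2-yloxy)-3-methoxyphenyl]-2-[4-(3-hydroxypropyl)-2,6-dimethoxyphenoxy]propane-1,3-diol | COc1cc([C@@H](O)[C@@H](CO)Oc2c(OC)cc(CCCO)cc2OC)ccc1OC(CO)CO | target

## Step count and least certain steps

Total step count: 9. Longest linear sequence: 7 steps (steps 1, 2, 3, 4, 7, 8, 9, from 1 and 2); the ring A branch (steps 5 and 6) joins at step 7.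

**Step 7 (key step).** The most likely failure is fragmentation of borate 17 by anti-elimination of boron and the C8 aryloxide in competition with the aryl shift, or a second addition of 16 to the product that triggers the same elimination. The absolute sense of both insertions rests on the director rule and should be confirmed on 6 by chemical correlation (methyl Grignard displacement, oxidation, comparison with a carbinol of known rotation) before material is committed.
Fallback, setting out from 12 and returning at 20: buffered H2O2 oxidation collapses the α-chloro boronate 12 to the aryloxy aldehyde (2R)-2-(4-allyl-2,6-dimethoxyphenoxy)-3-(benzyloxy)propanal F1. Addition of 16 at −78 °C should give the C7-epimeric allyl alcohols F2, which are oxidised with Dess–Martin periodinane to the aryl ketone F3. Transfer hydrogenation of F3 with RuCl(p-cymene)[(S,S)-TsDPEN] and HCO2H/NEt3 (catalyst enantiomer chosen by analogy with aryl alkyl ketones) should give the threo allyl alcohol F4 under reagent control. Hydroboration of F4 with excess 9-BBN gives the bis-boron adduct F5, and H2O2 oxidation of F5 returns to the route at 20. This replaces migration on boron with carbonyl addition and a catalyst-controlled reduction.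

**Step 3.** The most likely failure is slow capture of the hindered, weakly basic phenoxide by boron, so that chloride exchange at C8 (erosion of configuration) and dehydrochlorination gain ground.
Fallback, setting out from 4 and returning at 10: the insertion is run with LiCHBr2 (CH2Br2, LiN(iPr)2, THF, −78 °C, then ZnCl2) to give the bromo boronate (4S,5S)-2-[(1R)-2-(benzyloxy)-1-bromoethyl]-4,5-dicyclohexyl-1,3,2-dioxaborolane F6. Its better leaving group should let phenoxide 8 be taken up and shifted at lower temperature and without DMSO, giving 10.

**Step 8.** The most likely failure is β-elimination from the hydroperoxide borate, or incomplete oxidation of the hindered dioxaborolane under the mild base needed to avoid that elimination.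
Fallback, setting out from 18 and returning at 20: the diol is exchanged for fluoride with KHF2 (MeOH–H2O) to give the potassium trifluoroborate F7, which is oxidised rapidly near neutral pH with KHSO5 (as 2KHSO5·KHSO4·K2SO4, acetone–H2O) to the threo allyl alcohol F4. Hydroboration with excess 9-BBN to the bis-boron adduct F5 and H2O2 oxidation then give 20.

**Step 9.** The most likely failure is reductive cleavage of the benzylic C7–O bond, activated by the para-alkoxy group, before the three slower primary alkyl benzyl ethers are fully removed.
Fallback, setting out from 20 and returning at 21: both free hydroxyls are silylated (TBSOTf, 2,6-lutidine, CH2Cl2) to the bis-silyl ether F8, whose bulky benzylic silyl ether should resist hydrogenolysis. H2 over Pd/C in EtOAc then gives the debenzylated bis-silyl triol F9, and Bu4NF in THF releases 21.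

## Further compounds

F1 | step 7 | (2R)-2-(4-allyl-2,6-dimethoxyphenoxy)-3-(benzyloxy)propanal | O=C[C@@H](COCc1ccccc1)Oc1c(OC)cc(CC=C)cc1OC
F2 | step 7 | (2R)-2-(4-allyl-2,6-dimethoxyphenoxy)-3-(benzyloxy)-1-{4-[1,3-bis(benzyloxy)propan-2-yloxy]-3-methoxyphenyl}propan-1-ol, both C1 epimers | COc1cc(C(O)[C@@H](COCc2ccccc2)Oc2c(OC)cc(CC=C)cc2OC)ccc1OC(COCc1ccccc1)COCc1ccccc1
F3 | step 7 | (2R)-2-(4-allyl-2,6-dimethoxyphenoxy)-3-(benzyloxy)-1-{4-[1,3-bis(benzyloxy)propan-2-yloxy]-3-methoxyphenyl}propan-1-one | COc1cc(C(=O)[C@@H](COCc2ccccc2)Oc2c(OC)cc(CC=C)cc2OC)ccc1OC(COCc1ccccc1)COCc1ccccc1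
F4 | step 7 | (1R,2R)-2-(4-allyl-2,6-dimethoxyphenoxy)-3-(benzyloxy)-1-{4-[1,3-bis(benzyloxy)propan-2-yloxy]-3-methoxyphenyl}propan-1-ol | COc1cc([C@@H](O)[C@@H](COCc2ccccc2)Oc2c(OC)cc(CC=C)cc2OC)ccc1OC(COCc1ccccc1)COCc1ccccc1
F5 | step 7 | bis-boron adduct of F4 with 9-BBN (C7–O–B borinate and terminal C–B of the former allyl group) | COc1cc([C@@H](OB2C3CCCC2CCC3)[C@@H](COCc2ccccc2)Oc2c(OC)cc(CCCB3C4CCCC3CCC4)cc2OC)ccc1OC(COCc1ccccc1)COCc1ccccc1
F6 | step 3 | (4S,5S)-2-[(1R)-2-(benzyloxy)-1-bromoethyl]-4,5-dicyclohexyl-1,3,2-dioxaborolane | Br[C@@H](COCc1ccccc1)B1O[C@@H](C2CCCCC2)[C@H](C2CCCCC2)O1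
F7 | step 8 | potassium [(1R,2S)-2-(4-allyl-2,6-dimethoxyphenoxy)-3-(benzyloxy)-1-{4-[1,3-bis(benzyloxy)propan-2-yloxy]-3-methoxyphenyl}propyl]trifluoroborate | [K+].COc1cc([C@@H]([B-](F)(F)F)[C@@H](COCc2ccccc2)Oc2c(OC)cc(CC=C)cc2OC)ccc1OC(COCc1ccccc1)COCc1ccccc1
F8 | step 9 | (1R,2R)-3-(benzyloxy)-1-{4-[1,3-bis(benzyloxy)propan-2-yloxy]-3-methoxyphenyl}-1-(tert-butyldimethylsilyloxy)-2-{4-[3-(tert-butyldimethylsilyloxy)propyl]-2,6-dimethoxyphenoxy}propane | COc1cc([C@@H](O[Si](C)(C)C(C)(C)C)[C@@H](COCc2ccccc2)Oc2c(OC)cc(CCCO[Si](C)(C)C(C)(C)C)cc2OC)ccc1OC(COCc1ccccc1)COCc1ccccc1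
F9 | step 9 | (2R,3R)-3-(tert-butyldimethylsilyloxy)-2-{4-[3-(tert-butyldimethylsilyloxy)propyl]-2,6-dimethoxyphenoxy}-3-[4-(1,3-dihydroxypropan-2-yloxy)-3-methoxyphenyl]propan-1-ol | COc1cc([C@@H](O[Si](C)(C)C(C)(C)C)[C@@H](CO)Oc2c(OC)cc(CCCO[Si](C)(C)C(C)(C)C)cc2OC)ccc1OC(CO)CO
A1 | alternative 1 | ethyl (Z)-2-{4-[3-(tert-butyldimethylsilyloxy)propyl]-2,6-dimethoxyphenoxy}-3-[4-(2,2-dimethyl-1,3-dioxan-5-yloxy)-3-methoxyphenyl]acrylate | CCOC(=O)/C(Oc1c(OC)cc(CCCO[Si](C)(C)C(C)(C)C)cc1OC)=C/c1ccc(OC2COC(C)(C)OC2)c(OC)c1
A2 | alternative 1 | ethyl (2S,3R)-2-aryloxy-3-aryl-3-(pinacolboryl)propanoate, syn | COc1cc([C@@H](B2OC(C)(C)C(C)(C)O2)[C@@H](C(=O)OCC)Oc2c(OC)cc(CCCO[Si](C)(C)C(C)(C)C)cc2OC)ccc1OC1COC(C)(C)OC1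
A3 | alternative 2 | racemic ethyl 2-aryloxy-3-aryl-3-oxopropanoate | COc1cc(C(=O)C(C(=O)OCC)Oc2c(OC)cc(CCC(=O)OC)cc2OC)ccc1OC1COC(C)(C)OC1
A4 | alternative 2 | ethyl (2S,3R)-2-aryloxy-3-aryl-3-hydroxypropanoate, syn | COc1cc([C@@H](O)[C@@H](C(=O)OCC)Oc2c(OC)cc(CCC(=O)OC)cc2OC)ccc1OC1COC(C)(C)OC1
A5 | alternative 3 | 7,9-O-di-tert-butylsilylene (7R,8R)-triol with free C8 hydroxyl | COc1cc([C@@H](O[Si]2(C(C)(C)C)C(C)(C)C)[C@@H](CO2)O)ccc1OC(COCc1ccccc1)COCc1ccccc1
A6 | alternative 3 | 5-[3-(benzyloxy)propyl]-2-diazocyclohexane-1,3-dione | [N-]=[N+]=C1C(=O)CC(CCCOCc2ccccc2)CC1=O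
A7 | alternative 3 | 2-alkoxy-3-hydroxycyclohex-2-enone ether of the (7R,8R)-triol | COc1cc([C@@H](O[Si]2(C(C)(C)C)C(C)(C)C)[C@@H](CO2)OC2=C(O)CC(CCCOCc3ccccc3)CC2=O)ccc1OC(COCc1ccccc1)COCc1ccccc1
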